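# Proposed synthesis of 4,5'-dimethoxy-2',7-dimethyl-[1,1'-binaphthalene]-2,4',5,6'-tetrol (20)

## Analysis of the target

Target 20 is a 1,1'-binaphthalene made of two different trioxygenated methylnaphthalenes. With the numbering used throughout, the unprimed half is a 2-naphthol: ring A is C1 to C4 with C4a and C8a (axis at C1, OH at C2, H at C3, OMe at C4), and ring B is C5 to C8 (OH at C5, Me at C7). The primed half is a 1-naphthol-type unit: ring C carries the axis at C1', Me at C2', H at C3' and OH at C4', and ring D carries OMe at C5' and OH at C6'. There is no sp3 stereocentre; the only stereogenic element is the C1–C1' axis, flanked by the 2-OH, the 2'-Me and the peri positions C8 and C8', and the structure gives it no configuration. The four free phenols sit on very electron-rich rings (a 2-naphthol with a meta methoxy group, a catechol monoether on ring D), so 20 is prone to oxidation and the hydroxyls should be uncovered last under neutral, reducing conditions. Three things make the synthesis hard: the hindered bond between two different electron-rich naphthalenes, the placement of six oxygens and two methyl groups, and the need to tell the oxygens apart so that only O4 and O5' are methylated. The feature that invites the chosen move is ring A: C2 carries a free OH, its neighbour C1 carries an aryl group and no hydrogen, and C3–C4 is a CH=C(OMe) unit attached to C4a. This is the product pattern of the six-electron ring closure of an aryl ketene with a 1-methoxyethenyl group on the ortho carbon, where C2 is the ketene carbon, C1 its α-carbon, and C3/C4 the enol ether carbons. A ketene α-carbon bearing two aryl groups is in turn the product of a Wolff rearrangement of a 2-diazo-1,2-diaryl ethanone, so the C1–C1' bond can be made by a 1,2-aryl shift instead of a cross-coupling.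

## Retrosynthetic reasoning

20 to 19: the O–benzyl bonds at O5, O4' and O6' are cut. These three phenols are not created by the key step and are carried as benzyl ethers, which survive amide bases, organolithiums, palladium catalysis, titanium methylidenes and light. One neutral hydrogenolysis removes them at the end. The two methyl ethers and the free O2 need no protecting-group step because they are set by construction.

19 to 17 (through 18): ring A is opened at C2–C3. Retro-enolisation gives 18, and the reverse of a 6π electrocyclisation gives ketene 17, in which C2 is the ketene carbon and C3–C4 is a 1-methoxyethenyl group on C4a. This cut is chosen because both ends of the triene are then held on neighbouring carbons of ring B, so ring closure has no regiochemical choice. It also differentiates O2 (free, from the ketene) from O4 (methylated, from the enol ether). The forward reaction must outrun ketene dimerisation, which the intramolecular, electronically matched closure should do.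

17 to 16: the C1–C1' bond is cut. The reverse of a Wolff rearrangement returns the naphthyl group from C1 to the carbonyl carbon and gives diazo ketone 16. The crowded biaryl bond is therefore never made by joining two hindered sp2 carbons from separate molecules. In the forward direction it forms by an intramolecular shift driven by loss of nitrogen, and the same operation (step 11) then builds ring A around it.

16 to 15 to 10 + 14: the diazo group goes back to a CH2 (diazo transfer), and the C8a–C1 bond is cut as a ketone α-arylation of methyl ketone 10 with aryl triflate 14. This is the convergent point. The bond made is an aryl–CH2 bond to an unhindered carbon, far easier than the biaryl bond it will later turn into.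

14 to 13 to 12 to 11: the enol ether carbon C3 is removed (ester methylenation in the forward direction), the triflate goes back to a phenol, and the benzyl ether goes back to symmetric diol 11. In 11 the ester carbon (future C4) lies between two equivalent hydroxyls with the methyl para. Whichever hydroxyl is benzylated becomes O5 and the other becomes the attachment point C8a, so the substitution of ring B is fixed without any regiochemical question.

10 to 6 (through 9, 8, 7): the acetyl group at C1' comes from acylation of aryllithium 9, made from bromide 8. The bromine comes from para bromination of naphthol 6 (giving 7) followed by benzylation. The innate para reactivity of a 1-naphthol places the handle exactly on the future axis carbon.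

6 to 2 + 3 (through 4 and 5): ring C is cut at C4a'–C4' and C8a'–C1'. Aryne 5 and dienolate 4 assemble the ring in one step with Me at C2' and the OH at C4' peri to the OMe at C5'; the methoxy group on the aryne controls the orientation. Amide 2 comes from acid chloride 1.

## Alternatives that were turned down

Alternative 1: the textbook disconnection of the C1–C1' bond by Suzuki–Miyaura coupling. Bromide 8 would be coupled with 2-[2,5-bis(benzyloxy)-4-methoxy-7-methylnaphthalen-1-yl]-4,4,5,5-tetramethyl-1,3,2-dioxaborolane A1 to give 2,5-bis(benzyloxy)-1-[4,6-bis(benzyloxy)-5-methoxy-2-methylnaphthalen-1-yl]-4-methoxy-7-methylnaphthalene A2, and hydrogenolysis would give 20. It was turned down for three reasons: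
- The coupling joins two electron-rich partners that each carry an ortho substituent and a peri hydrogen, so transmetalation and reductive elimination are slow.
- The C–B bond of A1, flanked by an ortho alkoxy group, is prone to protodeboronation under the basic conditions.
- A1 needs its own multi-step naphthalene synthesis, including differentiation of O2, O4 and O5, so the route would be longer and the key step would simplify nothing.

Alternative 2: dehydrogenative disconnection of the same bond. 4-Methoxy-7-methylnaphthalene-2,5-diol A3 and 8-methoxy-3-methylnaphthalene-1,7-diol A4 would be joined by anodic cross-coupling (boron-doped diamond anode, hexafluoroisopropanol) between C1 of A3 (ortho to OH) and C4 of A4 (para to OH), giving 20 directly. It was turned down for four reasons: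
- Both partners oxidise at similar potentials, so homo-coupling competes.
- A3 has several nucleophilic positions (C1, C3, C6, C8).
- The coupling position of A4 is flanked by a methyl group, and its catechol monoether ring can be oxidised further to an ortho-quinone.
- Product 20 is more electron-rich than either monomer and would be over-oxidised; both naphthols still need full syntheses.

Alternative 3: ring A built by a Danheiser-type benzannulation. 1-[4,6-Bis(benzyloxy)-5-methoxy-2-methylnaphthalen-1-yl]-2-[3-(benzyloxy)-5-methylphenyl]-2-diazoethan-1-one A5 would be photolysed with (triisopropylsilyloxy)ethyne. Wolff rearrangement, [2+2] cycloaddition, four-electron ring opening and 6π closure onto the aryl ring would give 8-(benzyloxy)-4-[4,6-bis(benzyloxy)-5-methoxy-2-methylnaphthalen-1-yl]-6-methyl-3-[(triisopropylsilyl)oxy]naphthalen-1-ol A6. This forms three C–C bonds at once but was turned down for three reasons: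
- The final closure can occur at either ortho carbon of the 3-(benzyloxy)-5-methylphenyl ring, and nothing in the substrate decides between them.
- The oxygens arrive the wrong way round (free OH where the methyl ether is needed, silyl ether where the free OH is needed), which costs a methylation and a desilylation.
- The unsubstituted silyloxyalkyne is a labile reagent that must be made separately.

Key step: step 11

## Route

Assumption: the target is drawn without configuration at the C1–C1' axis, so the racemic mixture of atropisomers is the goal and the route sets no axial configuration.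

Step 1
Reactants: 1 3-methylbut-2-enoyl chloride
Product: 2 N,N-diethyl-3-methylbut-2-enamide
Conditions: Et2NH (2.2 equiv), CH2Cl2, 0 °C to 20 °C
Reagents that add atoms: diethylamine, CCNCC
Why: Acylation of a secondary amine by an acid chloride (Schotten–Baumann type); the excess amine takes up HCl and the low temperature avoids deconjugation of the double bond.

Step 2
Reactants: 2 N,N-diethyl-3-methylbut-2-enamide; 3 1-(benzyloxy)-4-bromo-2-methoxybenzene
Product: 6 7-(benzyloxy)-8-methoxy-3-methylnaphthalen-1-ol, via lithium dienolate 4 (not isolated), via aryne 5 (not isolated)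
Conditions: LiN(iPr)2 (4 equiv), 2 (2 equiv), THF, −78 °C; then 3, −78 °C to 20 °C; aq. NH4Cl
Reagents that add atoms: none
Why: Aryne–dienolate annulation: the base deprotonates 2 at a γ-methyl group to give 4 and removes the proton of 3 between Br and OMe, and loss of LiBr gives 5. The γ-carbon of 4 adds to the aryne carbon remote from OMe (the anion forms next to OMe, an orientation the para benzyloxy group reinforces), the aryl anion acylates on the amide carbon, and enolisation gives the naphthol with OMe peri to OH.

Step 3
Reactants: 6 7-(benzyloxy)-8-methoxy-3-methylnaphthalen-1-ol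
Product: 7 7-(benzyloxy)-4-bromo-8-methoxy-3-methylnaphthalen-1-ol
Conditions: NBS (1.0 equiv), MeCN, −20 °C to 0 °C, dark
Reagents that add atoms: N-bromosuccinimide, O=C1CCC(=O)N1Br
Why: Electrophilic aromatic bromination para to the free naphthol OH, the strongest donor in the molecule. The OH is tied to the peri methoxy group by a hydrogen bond and the ortho position lies between OH and methyl, so the para position should be preferred.

Step 4
Reactants: 7 7-(benzyloxy)-4-bromo-8-methoxy-3-methylnaphthalen-1-ol
Product: 8 4,6-bis(benzyloxy)-1-bromo-5-methoxy-2-methylnaphthalene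
Conditions: BnBr, K2CO3, DMF, 50 °C
Reagents that add atoms: benzyl bromide, BrCc1ccccc1
Why: Williamson ether synthesis on the naphthoxide; the benzyl ether masks O4' until the last step and is inert to the organolithium, palladium and ketene chemistry that follows.

Step 5
Reactants: 8 4,6-bis(benzyloxy)-1-bromo-5-methoxy-2-methylnaphthalene
Product: 10 1-[4,6-bis(benzyloxy)-5-methoxy-2-methylnaphthalen-1-yl]ethan-1-one, via aryllithium 9 (not isolated)
Conditions: n-BuLi, THF, −78 °C; MeC(O)N(OMe)Me, −78 °C to 0 °C; aq. NH4Cl
Reagents that add atoms: N-methoxy-N-methylacetamide, CC(=O)N(C)OC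
Why: Bromine–lithium exchange is much faster than benzylic deprotonation at −78 °C, and the aryllithium adds once to the Weinreb amide because the chelated tetrahedral adduct releases the ketone only on work-up.

Step 6
Reactants: 11 methyl 2,6-dihydroxy-4-methylbenzoate
Product: 12 methyl 2-(benzyloxy)-6-hydroxy-4-methylbenzoate
Conditions: BnBr (1.0 equiv), K2CO3, acetone, 56 °C
Reagents that add atoms: benzyl bromide, BrCc1ccccc1
Why: Williamson ether synthesis on a symmetric diol, so only one mono-ether can form. After the first alkylation the remaining OH is held in a hydrogen bond to the ester carbonyl and reacts more slowly, and recovered 11 can be recycled.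

Step 7
Reactants: 12 methyl 2-(benzyloxy)-6-hydroxy-4-methylbenzoate
Product: 13 methyl 2-(benzyloxy)-4-methyl-6-[(trifluoromethanesulfonyl)oxy]benzoate
Conditions: Tf2O, pyridine, CH2Cl2, 0 °C
Reagents that add atoms: trifluoromethanesulfonic anhydride, O=S(=O)(OS(=O)(=O)C(F)(F)F)C(F)(F)F
Why: O-sulfonylation of the phenol; it turns the second oxygen of 11 into the leaving group for the palladium-catalysed coupling in step 9.

Step 8
Reactants: 13 methyl 2-(benzyloxy)-4-methyl-6-[(trifluoromethanesulfonyl)oxy]benzoate
Product: 14 3-(benzyloxy)-2-(1-methoxyethenyl)-5-methylphenyl trifluoromethanesulfonate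
Conditions: Cp2TiMe2 (3 equiv), toluene–THF, 70 °C, dark; purification on base-washed silica
Reagents that add atoms: dimethyltitanocene, C[Ti](C)(C1C=CC=C1)C1C=CC=C1
Why: Petasis methylenation: thermolysis of Cp2TiMe2 gives Cp2Ti=CH2, which adds to the ester carbonyl by [2+2] cycloaddition and cycloreverts to the methyl enol ether. The reagent is neither acidic nor basic and should leave the aryl triflate and the benzyl ether untouched.

Step 9
Reactants: 10 1-[4,6-bis(benzyloxy)-5-methoxy-2-methylnaphthalen-1-yl]ethan-1-one; 14 3-(benzyloxy)-2-(1-methoxyethenyl)-5-methylphenyl trifluoromethanesulfonate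
Product: 15 1-[4,6-bis(benzyloxy)-5-methoxy-2-methylnaphthalen-1-yl]-2-[3-(benzyloxy)-2-(1-methoxyethenyl)-5-methylphenyl]ethan-1-one
Conditions: Pd2(dba)3 (2.5 mol%), XPhos (6 mol%), Cs2CO3, toluene, 90 °C
Reagents that add atoms: none
Why: Palladium-catalysed ketone α-arylation (Buchwald–Hartwig type): oxidative addition of the triflate to zerovalent palladium, binding of the enolate of 10 and reductive elimination form the aryl–CH2 bond. Only the acetyl methyl of 10 can enolise, a second arylation is held back by crowding, and the carbonate base spares the triflate and the enol ether.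

Step 10
Reactants: 15 1-[4,6-bis(benzyloxy)-5-methoxy-2-methylnaphthalen-1-yl]-2-[3-(benzyloxy)-2-(1-methoxyethenyl)-5-methylphenyl]ethan-1-one
Product: 16 1-[4,6-bis(benzyloxy)-5-methoxy-2-methylnaphthalen-1-yl]-2-[3-(benzyloxy)-2-(1-methoxyethenyl)-5-methylphenyl]-2-diazoethan-1-one
Conditions: 4-acetamidobenzenesulfonyl azide, DBU, MeCN, 0 °C to 20 °C, dark; used at once
Reagents that add atoms: 4-acetamidobenzenesulfonyl azide, CC(=O)Nc1ccc(cc1)S(=O)(=O)N=[N+]=[N-]
Why: Regitz diazo transfer: the methylene group, activated by both the carbonyl and the aryl ring, is deprotonated by DBU, the enolate attacks the terminal nitrogen of the sulfonyl azide, and loss of the sulfonamide gives the diazo ketone.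

Step 11
Reactants: 16 1-[4,6-bis(benzyloxy)-5-methoxy-2-methylnaphthalen-1-yl]-2-[3-(benzyloxy)-2-(1-methoxyethenyl)-5-methylphenyl]-2-diazoethan-1-one
Product: 19 5-(benzyloxy)-1-[4,6-bis(benzyloxy)-5-methoxy-2-methylnaphthalen-1-yl]-4-methoxy-7-methylnaphthalen-2-ol, via diaryl ketene 17 (not isolated), via 3H-naphthalen-2-one 18 (not isolated)
Conditions: hν (450 nm LEDs), toluene (0.01 M), N2, 20 °C; then 50 °C, 30 min
Reagents that add atoms: none
Why: Light expels N2 from 16 and the 2-methylnaphthyl group shifts from the carbonyl carbon to the carbene carbon (Wolff rearrangement), which forms the C1–C1' bond intramolecularly and gives diaryl ketene 17. In 17 the ketene C=C, the C8a=C4a bond of the arene and the 1-methoxyethenyl group form a 1,3,5-hexatriene whose ends are the ketene carbon (future C2) and the enol ether CH2 (future C3). Thermal disrotatory 6π electrocyclisation closes ring A as a six-membered ring and gives 18; the electron-rich CH2 adds to the electrophilic ketene carbon, so the pericyclic and the polar description agree. 18 is an ortho-quinoid ketone and enolises at once to naphthol 19, which restores both aromatic rings. The closest known reaction types are the light-induced conversion of 2-diazo-1,2-diaryl ethanones into diaryl ketenes and the 6π closure of ortho-alkenylaryl and dienyl ketenes to 2-naphthols and phenols, the ring-forming half of the Danheiser benzannulation. No stereocentre is formed and the new axis arises racemic. The step needs the ketene to react with the enol ether rather than with an aryl ring and to close in one orientation only; the substrate secures both, because the only 6π partner sits on the carbon next to the ketene-bearing carbon and both ortho positions of the migrated naphthyl group (C2' with its methyl, C8a') are blocked. The ketene carbon becomes the free 2-OH and the enol ether oxygen becomes the 4-OMe, so the two oxygens of ring A are differentiated without a protecting group; high dilution and exclusion of nucleophiles keep the ketene from dimerising or being trapped.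

Step 12
Reactants: 19 5-(benzyloxy)-1-[4,6-bis(benzyloxy)-5-methoxy-2-methylnaphthalen-1-yl]-4-methoxy-7-methylnaphthalen-2-ol
Product: 20 4,5'-dimethoxy-2',7-dimethyl-[1,1'-binaphthalene]-2,4',5,6'-tetrol
Conditions: H2 (1 atm), 10% Pd/C, EtOAc–MeOH, 20 °C; work-up under N2
Reagents that add atoms: none
Why: Hydrogenolysis of the three benzyl ethers under neutral conditions; the methyl ethers and the naphthalene rings are not touched, and the reducing medium protects the electron-rich tetraphenol from oxidation.

## Compound list

1 | 3-methylbut-2-enoyl chloride | CC(C)=CC(=O)Cl | starting material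
2 | N,N-diethyl-3-methylbut-2-enamide | CCN(CC)C(=O)C=C(C)C | intermediate
3 | 1-(benzyloxy)-4-bromo-2-methoxybenzene | COc1cc(Br)ccc1OCc1ccccc1 | starting material
4 | lithium 1-(diethylamino)-3-methylbuta-1,3-dien-1-olate (enolate geometry not defined) | [Li+].[O-]C(=CC(C)=C)N(CC)CC | intermediate
5 | 4-(benzyloxy)-3-methoxybenzyne | COC1=C(OCc2ccccc2)C=CC#C1 | intermediate
6 | 7-(benzyloxy)-8-methoxy-3-methylnaphthalen-1-ol | Cc1cc(O)c2c(OC)c(OCc3ccccc3)ccc2c1 | intermediate
7 | 7-(benzyloxy)-4-bromo-8-methoxy-3-methylnaphthalen-1-ol | Cc1cc(O)c2c(OC)c(OCc3ccccc3)ccc2c1Br | intermediate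
8 | 4,6-bis(benzyloxy)-1-bromo-5-methoxy-2-methylnaphthalene | Cc1cc(OCc2ccccc2)c2c(OC)c(OCc3ccccc3)ccc2c1Br | intermediate
9 | [4,6-bis(benzyloxy)-5-methoxy-2-methylnaphthalen-1-yl]lithium | [Li]c1c(C)cc(OCc2ccccc2)c2c(OC)c(OCc3ccccc3)ccc12 | intermediate
10 | 1-[4,6-bis(benzyloxy)-5-methoxy-2-methylnaphthalen-1-yl]ethan-1-one | CC(=O)c1c(C)cc(OCc2ccccc2)c2c(OC)c(OCc3ccccc3)ccc12 | intermediate
11 | methyl 2,6-dihydroxy-4-methylbenzoate | COC(=O)c1c(O)cc(C)cc1O | starting material
12 | methyl 2-(benzyloxy)-6-hydroxy-4-methylbenzoate | COC(=O)c1c(O)cc(C)cc1OCc1ccccc1 | intermediate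
13 | methyl 2-(benzyloxy)-4-methyl-6-[(trifluoromethanesulfonyl)oxy]benzoate | COC(=O)c1c(OCc2ccccc2)cc(C)cc1OS(=O)(=O)C(F)(F)F | intermediate
14 | 3-(benzyloxy)-2-(1-methoxyethenyl)-5-methylphenyl trifluoromethanesulfonate | C=C(OC)c1c(OCc2ccccc2)cc(C)cc1OS(=O)(=O)C(F)(F)F | intermediate
15 | 1-[4,6-bis(benzyloxy)-5-methoxy-2-methylnaphthalen-1-yl]-2-[3-(benzyloxy)-2-(1-methoxyethenyl)-5-methylphenyl]ethan-1-one | C=C(OC)c1c(OCc2ccccc2)cc(C)cc1CC(=O)c1c(C)cc(OCc2ccccc2)c2c(OC)c(OCc3ccccc3)ccc12 | intermediate
16 | 1-[4,6-bis(benzyloxy)-5-methoxy-2-methylnaphthalen-1-yl]-2-[3-(benzyloxy)-2-(1-methoxyethenyl)-5-methylphenyl]-2-diazoethan-1-one | C=C(OC)c1c(OCc2ccccc2)cc(C)cc1C(=[N+]=[N-])C(=O)c1c(C)cc(OCc2ccccc2)c2c(OC)c(OCc3ccccc3)ccc12 | intermediate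
17 | 2-[4,6-bis(benzyloxy)-5-methoxy-2-methylnaphthalen-1-yl]-2-[3-(benzyloxy)-2-(1-methoxyethenyl)-5-methylphenyl]ethen-1-one (diaryl ketene) | C=C(OC)c1c(OCc2ccccc2)cc(C)cc1C(=C=O)c1c(C)cc(OCc2ccccc2)c2c(OC)c(OCc3ccccc3)ccc12 | intermediate
18 | 5-(benzyloxy)-1-[4,6-bis(benzyloxy)-5-methoxy-2-methylnaphthalen-1-yl]-4-methoxy-7-methylnaphthalen-2(3H)-one | O=C1CC(OC)=C2C(OCc3ccccc3)=CC(C)=CC2=C1c1c(C)cc(OCc2ccccc2)c2c(OC)c(OCc3ccccc3)ccc12 | intermediate
19 | 5-(benzyloxy)-1-[4,6-bis(benzyloxy)-5-methoxy-2-methylnaphthalen-1-yl]-4-methoxy-7-methylnaphthalen-2-ol | COc1cc(O)c(-c2c(C)cc(OCc3ccccc3)c3c(OC)c(OCc4ccccc4)ccc23)c2cc(C)cc(OCc3ccccc3)c12 | intermediate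
20 | 4,5'-dimethoxy-2',7-dimethyl-[1,1'-binaphthalene]-2,4',5,6'-tetrol (racemic axis) | COc1cc(O)c(-c2c(C)cc(O)c3c(OC)c(O)ccc23)c2cc(C)cc(O)c12 | target

## Step count and least certain steps

Total step count: 12. Longest linear sequence: 9 steps (steps 1, 2, 3, 4, 5, 9, 10, 11, 12).

Step 11 (key step). What may go wrong: the keto carbene may be intercepted by the neighbouring enol ether before the naphthyl group shifts, or the diazo group may cyclise onto the enol ether during handling. Either process consumes 16 without forming the ketene. The fallback reaches ketene 17 without a carbene and sets out from 8 and 14: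
- Bromide 8 is coupled with the Reformatsky reagent BrZnCH2CO2Me (Pd2(dba)3, P(tBu)3, THF) to give methyl 2-[4,6-bis(benzyloxy)-5-methoxy-2-methylnaphthalen-1-yl]acetate F1.
- Palladium-catalysed α-arylation of the lithium enolate of F1 (LiN(SiMe3)2, Pd2(dba)3, P(tBu)3, toluene) with triflate 14 gives methyl 2-[4,6-bis(benzyloxy)-5-methoxy-2-methylnaphthalen-1-yl]-2-[3-(benzyloxy)-2-(1-methoxyethenyl)-5-methylphenyl]acetate F2.
- KOSiMe3 in THF cleaves the methyl ester without acid and gives potassium 2-[4,6-bis(benzyloxy)-5-methoxy-2-methylnaphthalen-1-yl]-2-[3-(benzyloxy)-2-(1-methoxyethenyl)-5-methylphenyl]acetate F3.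
- Oxalyl chloride converts the salt into 2-[4,6-bis(benzyloxy)-5-methoxy-2-methylnaphthalen-1-yl]-2-[3-(benzyloxy)-2-(1-methoxyethenyl)-5-methylphenyl]acetyl chloride F4.
- Et3N at 20 °C eliminates HCl from F4 to give ketene 17, which closes to 19 as in step 11.

Step 2. What may go wrong: deprotonation of 3 at the other position next to bromine would lead to the regioisomeric aryne, and the amide bases may add to the aryne in competition with dienolate 4. The fallback builds the same ring stepwise by directed metalation and anionic cyclisation, sets out from 3 and comes back at 6: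
- 3 is lithiated between Br and OMe (LiN(iPr)2, THF, −78 °C) and quenched with diethylcarbamoyl chloride to give N,N-diethyl-3-(benzyloxy)-6-bromo-2-methoxybenzamide F5.
- Stille coupling with tributyl(2-methylprop-2-en-1-yl)stannane (Pd(PPh3)4, toluene, 100 °C) gives N,N-diethyl-3-(benzyloxy)-2-methoxy-6-(2-methylprop-2-en-1-yl)benzamide F6.
- LiN(iPr)2 deprotonates the benzylic CH2 of F6, the allyl anion attacks the amide carbon through its far end, and loss of diethylamide with enolisation gives 6.

Step 8. What may go wrong: slow methylenation at the doubly ortho-substituted ester, attack of the titanium reagent on the sulfonate at the temperature needed, and hydrolysis of the enol ether on purification. The fallback methylenates before the triflate is in place, with a more reactive methylidene source at low temperature; it sets out from 12 and comes back at 14: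
- 12 is silylated (t-BuMe2SiCl, imidazole, DMF) to methyl 2-(benzyloxy)-6-[(tert-butyldimethylsilyl)oxy]-4-methylbenzoate F7.
- Cp2Ti(μ-Cl)(μ-CH2)AlMe2 with pyridine in THF–toluene at −40 °C to 0 °C gives {[3-(benzyloxy)-2-(1-methoxyethenyl)-5-methylphenyl]oxy}(tert-butyl)dimethylsilane F8.
- CsF in DMF releases caesium 3-(benzyloxy)-2-(1-methoxyethenyl)-5-methylphenolate F9, which is triflated in the same flask with PhN(SO2CF3)2 to give 14.

Step 9. What may go wrong: slow reductive elimination from the ortho-substituted arylpalladium enolate and cleavage of the S–O bond of the triflate by the base. The fallback makes the acyl–naphthyl bond instead of the aryl–CH2 bond; it sets out from 14 and 8 and comes back at 15: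
- 14 is coupled with BrZnCH2CO2Me (Pd2(dba)3, P(tBu)3, THF) to give methyl 2-[3-(benzyloxy)-2-(1-methoxyethenyl)-5-methylphenyl]acetate F10.
- Me(MeO)NH·HCl and i-PrMgCl in THF at −20 °C convert F10 into 2-[3-(benzyloxy)-2-(1-methoxyethenyl)-5-methylphenyl]-N-methoxy-N-methylacetamide F11.
- Aryllithium 9, made from 8 as in step 5, is added to F11 at −78 °C and gives 15 after a buffered work-up.

Step 10. What may go wrong: incomplete diazo transfer at the hindered methylene group, and slow cyclisation of the diazo group onto the enol ether if the reaction has to be warmed. The fallback is a deacylative diazo transfer; it sets out from 15 and comes back at 16: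
- The lithium enolate of 15 (LiN(SiMe3)2, THF, −78 °C) is acylated with CF3CO2CH2CF3 to give 1-[4,6-bis(benzyloxy)-5-methoxy-2-methylnaphthalen-1-yl]-2-[3-(benzyloxy)-2-(1-methoxyethenyl)-5-methylphenyl]-4,4,4-trifluorobutane-1,3-dione F12.
- Methanesulfonyl azide, Et3N and water in MeCN at 20 °C transfer the diazo group with loss of the trifluoroacetyl group and give 16.

## Further compounds

F1 | step 11 | methyl 2-[4,6-bis(benzyloxy)-5-methoxy-2-methylnaphthalen-1-yl]acetate | COC(=O)Cc1c(C)cc(OCc2ccccc2)c2c(OC)c(OCc3ccccc3)ccc12
F2 | step 11 | methyl 2-[4,6-bis(benzyloxy)-5-methoxy-2-methylnaphthalen-1-yl]-2-[3-(benzyloxy)-2-(1-methoxyethenyl)-5-methylphenyl]acetate (racemic) | COC(=O)C(c1cc(C)cc(OCc2ccccc2)c1C(=C)OC)c1c(C)cc(OCc2ccccc2)c2c(OC)c(OCc3ccccc3)ccc12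
F3 | step 11 | potassium 2-[4,6-bis(benzyloxy)-5-methoxy-2-methylnaphthalen-1-yl]-2-[3-(benzyloxy)-2-(1-methoxyethenyl)-5-methylphenyl]acetate (racemic) | [K+].[O-]C(=O)C(c1cc(C)cc(OCc2ccccc2)c1C(=C)OC)c1c(C)cc(OCc2ccccc2)c2c(OC)c(OCc3ccccc3)ccc12
F4 | step 11 | 2-[4,6-bis(benzyloxy)-5-methoxy-2-methylnaphthalen-1-yl]-2-[3-(benzyloxy)-2-(1-methoxyethenyl)-5-methylphenyl]acetyl chloride (racemic) | ClC(=O)C(c1cc(C)cc(OCc2ccccc2)c1C(=C)OC)c1c(C)cc(OCc2ccccc2)c2c(OC)c(OCc3ccccc3)ccc12
F5 | step 2 | N,N-diethyl-3-(benzyloxy)-6-bromo-2-methoxybenzamide | CCN(CC)C(=O)c1c(Br)ccc(OCc2ccccc2)c1OC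
F6 | step 2 | N,N-diethyl-3-(benzyloxy)-2-methoxy-6-(2-methylprop-2-en-1-yl)benzamide | CCN(CC)C(=O)c1c(CC(C)=C)ccc(OCc2ccccc2)c1OC
F7 | step 8 | methyl 2-(benzyloxy)-6-[(tert-butyldimethylsilyl)oxy]-4-methylbenzoate | COC(=O)c1c(OCc2ccccc2)cc(C)cc1O[Si](C)(C)C(C)(C)C
F8 | step 8 | {[3-(benzyloxy)-2-(1-methoxyethenyl)-5-methylphenyl]oxy}(tert-butyl)dimethylsilane | C=C(OC)c1c(OCc2ccccc2)cc(C)cc1O[Si](C)(C)C(C)(C)C
F9 | step 8 | caesium 3-(benzyloxy)-2-(1-methoxyethenyl)-5-methylphenolate | [Cs+].[O-]c1cc(C)cc(OCc2ccccc2)c1C(=C)OC
F10 | step 9 | methyl 2-[3-(benzyloxy)-2-(1-methoxyethenyl)-5-methylphenyl]acetate | COC(=O)Cc1cc(C)cc(OCc2ccccc2)c1C(=C)OC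
F11 | step 9 | 2-[3-(benzyloxy)-2-(1-methoxyethenyl)-5-methylphenyl]-N-methoxy-N-methylacetamide | CON(C)C(=O)Cc1cc(C)cc(OCc2ccccc2)c1C(=C)OC
F12 | step 10 | 1-[4,6-bis(benzyloxy)-5-methoxy-2-methylnaphthalen-1-yl]-2-[3-(benzyloxy)-2-(1-methoxyethenyl)-5-methylphenyl]-4,4,4-trifluorobutane-1,3-dione (racemic) | FC(F)(F)C(=O)C(c1cc(C)cc(OCc2ccccc2)c1C(=C)OC)C(=O)c1c(C)cc(OCc2ccccc2)c2c(OC)c(OCc3ccccc3)ccc12
A1 | alternative 1 | 2-[2,5-bis(benzyloxy)-4-methoxy-7-methylnaphthalen-1-yl]-4,4,5,5-tetramethyl-1,3,2-dioxaborolane | COc1cc(OCc2ccccc2)c(B2OC(C)(C)C(C)(C)O2)c2cc(C)cc(OCc3ccccc3)c12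
A2 | alternative 1 | 2,5-bis(benzyloxy)-1-[4,6-bis(benzyloxy)-5-methoxy-2-methylnaphthalen-1-yl]-4-methoxy-7-methylnaphthalene | COc1cc(OCc2ccccc2)c(-c2c(C)cc(OCc3ccccc3)c3c(OC)c(OCc4ccccc4)ccc23)c2cc(C)cc(OCc3ccccc3)c12
A3 | alternative 2 | 4-methoxy-7-methylnaphthalene-2,5-diol | COc1cc(O)cc2cc(C)cc(O)c12
A4 | alternative 2 | 8-methoxy-3-methylnaphthalene-1,7-diol | Cc1cc(O)c2c(OC)c(O)ccc2c1
A5 | alternative 3 | 1-[4,6-bis(benzyloxy)-5-methoxy-2-methylnaphthalen-1-yl]-2-[3-(benzyloxy)-5-methylphenyl]-2-diazoethan-1-one | Cc1cc(OCc2ccccc2)cc(c1)C(=[N+]=[N-])C(=O)c1c(C)cc(OCc2ccccc2)c2c(OC)c(OCc3ccccc3)ccc12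
A6 | alternative 3 | 8-(benzyloxy)-4-[4,6-bis(benzyloxy)-5-methoxy-2-methylnaphthalen-1-yl]-6-methyl-3-[(triisopropylsilyl)oxy]naphthalen-1-ol | Oc1cc(O[Si](C(C)C)(C(C)C)C(C)C)c(-c2c(C)cc(OCc3ccccc3)c3c(OC)c(OCc4ccccc4)ccc23)c2cc(C)cc(OCc3ccccc3)c12
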